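## Structural features

The target has four oxygenated benzene rings: ring A (the 4-hydroxy-3-methoxybenzoyl group), ring B (the central 2-hydroxy-3-methoxyphenyl ring), ring C (the benzene ring of the 2,3-dihydrobenzofuran) and ring D (the 4-hydroxy-3-methoxyphenyl group on C2 of that heterocycle). Rings B and C are bridged by a cis-fused 3,7-dioxabicyclo[3.3.0]octane (furofuran; C7/C8/C9 on the ring B side, C7′/C8′/C9′ on the ring C side). Its four contiguous centres C7 (S), C8 (R), C8′ (R) and C7′ (S) hold both aryl groups exo. Ring C is fused to the dihydrofuran O1–C2–C3–C3a–C7a, where C2 (S, ring D) and C3 (S, CH2OH) are neighbours in the less stable cis arrangement; ring B carries, ortho to its phenol, the chain C8″(S)H(CH2OH)–C7″(=O)–ring A. C8″ is α to a ketone, benzylic and β to a hydroxyl, so base can epimerise it, eliminate water or release formaldehyde, and acid can close the ring B phenol onto the ketone and dehydrate to a benzofuran. The benzylic C–O bonds at C2, C7 and C7′ can ionise under acid, which would turn the cis-dihydrobenzofuran into the trans isomer and scramble the exo aryl groups. The real difficulty is that the three stereochemical regions (C8″; C7–C8–C8′–C7′; C2–C3) are insulated from each other by benzene rings, so each must be set in the absolute sense by a reagent, and the cis C2/C3 pair must be made under kinetic control. The key step uses the fact that the ring O1–C2–C3–C3a–C7a with ring D on C2 is the pyranone ring of a flavanone minus its carbonyl carbon: a 1,2-shift of C4a (the future C3a) from C4 to C3 contracts the ring, and the expelled C4 becomes the C3 hydroxymethyl carbon.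

## Logic of the disconnections

40 ⇒ 39. The five O–Si bonds are cut. Every hydroxyl is carried as a silyl ether so that a single fluoride treatment is the only operation performed on the base- and acid-sensitive keto alcohol. The forward step must stay near neutral.

39 ⇒ 30 + 36 (through 37 and 38). The C8″–aryl bond to ring B is cut. This is the most convergent cut, and it lets C8″ be set late by a chiral nickel catalyst in a stereoconvergent coupling of racemic 36. The forward step needs an organozinc next to a silyloxy group without silyl migration, and non-basic conditions.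

36 ⇒ 34 ⇒ 33 ⇒ 7 + 31 (through 35 and 32). The C–Br bond, the C7″ oxidation level and the C7″–ring A bond are removed in turn. The racemic bromide is acceptable because the coupling is stereoconvergent. The forward bromination must be regioselective for the only enolisable position.

30 ⇒ 29 ⇒ 28. After the ring B silyl ether, both benzylic C–O bonds of the furofuran (C7–O and C7′–O) are cut. This removes two rings and two stereocentres that need not be controlled earlier. The forward closure must ionise C7 and C7′ (helped by the free ring B phenol and the para oxygen of ring C) but not C2.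

28 ⇒ 27 ⇒ 26. Carbinol, CH2OH and phenol are traced back to ketone, lactone, lactone acetal and pivalate, and the ketone to a dithiane. One hydride step must reduce all of them and release the auxiliary alcohol.

26 ⇒ 20 + 23 + 22 (through 24 and 25). The C7′–C8′ and C8–C7 bonds are cut in a three-component union. C8′ and C8 are set by the acetal centre of 23. The forward step needs 1,4-addition anti to the alkoxy group and trapping anti to the new substituent.

20 ⇒ 19 ⇒ 17 (through 18) ⇒ 16 ⇒ 15; 22 ⇒ 21. These are functional group changes: thioacetal, formyl for bromine, silyl ether, ester reduction, acylation. The ester reduction must not epimerise C3.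

15 ⇒ 13 (through 14). The C3–C3a bond is cut by reinserting the ester carbon between C3 and C3a. The cis-dihydrobenzofuran becomes a 3-diazoflavanone with one stereocentre. The forward step must favour aryl migration over hydride shift and give kinetic protonation at C3.

13 ⇒ 10 (through 11 and 12). The diazo group is removed. The forward diazo transfer must not open the pyranone ring.

10 ⇒ 5 + 9. The C2–ring D bond is cut. An achiral chromone and a boronic acid are joined with a chiral rhodium catalyst that sets C2.

5 ⇒ 2 + 3 (through 4) ⇒ 1; 9 ⇒ 7 (through 8) ⇒ 6. The chromone C2 carbon and the bromine are removed, and the boronic acid goes back to the bromophenol.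

## Other disconnections considered

Alternative 1: The cut is through both benzylic C–O bonds of the furofuran (C7–O and C7′–O), back to the open-chain tetraol A1 (ring B as free bromophenol, the phenylcoumaran hydroxyls as pivalates). Forward, catalytic camphorsulfonic acid would ionise both benzylic carbinols of A1, and each cation would be captured by the primary hydroxyl four atoms away to give A2.
- In its favour: two rings and the C7/C7′ centres arise in one catalytic operation, and the carbinol configurations of A1 do not matter, so only C8 and C8′ need prior control. The pivalate on ring D lowers the electron density that would help C2–O1 ionise.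
- Against it here: the exo,exo outcome rests on kinetic control, since the product ethers can re-ionise. Pivalates do not survive organolithium or hydride steps, so they must be installed late and removed at the end by base or hydride, which the C8″ keto alcohol tolerates poorly. The plan does nothing for the cis C2/C3 pair, which would need a separate asymmetric method.
- Comparison: the chosen route closes its furofuran by the same kind of ionisation (step 16), as a subordinate step, so on mechanism and bonds formed the two are equal. The alternative is the better in shielding ring D as an ester during the acid step. The chosen plan is the better in ending with fluoride and in deriving C3 from C2. Step count for the furofuran is equal; protecting-group changes make the alternative longer overall.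

Alternative 2: The cut is through C7–C8 and C9′–C8′, back to the γ-aryl butenolide A3 and the α-chloro (trimethylsilyl)methyl ether A4. Forward, CsF would remove silicon and chloride from A4, and the resulting C7–O–C9′ carbonyl ylide would add across C8=C8′ of A3, anti to the γ-aryl group, to give lactone A5.
- In its favour: it is convergent, forms two C–C bonds and one ring at once, and derives the whole bicycle from the single centre C7′ of A3. It uses fluoride and no acid, so the cis-dihydrobenzofuran is not at risk; on this point it is the better of the two.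
- Against it here: the ylide is short-lived and nothing enforces which terminus bonds to C8 or whether ring B ends exo at C7. The γ-hydrogen of A3 is benzylic and vinylogously acidic, so fluoride could racemise C7′. A5 is a lactone, so C9 must still be reduced to CH2 by ring opening and re-closure. The methoxymethyl ether needs acid and the pivalates need base for removal.
- Comparison: both plans take C8/C8′ from a butenolide, but here a permanent centre controls, while in the chosen plan the removable acetal centre of 23 does. The core-forming step is the better (one step against steps 13–16). The route to A3, the lactone-to-ether reduction and the deprotections make the total no shorter.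

Alternative 3: The cut is through C8–C8′ and the O–C7′ bond, back to the epoxy cinnamyl ether A6. Forward, Cp2TiCl (trivalent titanium) would open the epoxide at C8; C8 would add 5-exo to C8′ of the cinnamyl alkene. The benzylic C7′ centre would be captured by a second Cp2TiCl, and iodine would make C7′ electrophilic for attack by the C9 titanium alkoxide, giving A7.
- In its favour: both rings and the central C–C bond form in one flask from an ether of two simple pieces, without acid. A7 carries the same kind of silyl protection as 30, so the endgame would be equal. About four steps from the aldehyde stage would replace six (11, 13–17), so it is the better on step economy.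
- Against it here: C8, C8′ and C7′ depend on substrate-controlled selectivity relative to C7. The trans preference of the radical closure and the exo closure at C7′ are likely to be only moderate. Two equivalents of titanium are needed, and the benzylic iodide stage is itself an ionising, acid-releasing stage.
- Comparison: radical then ionic closure against anionic additions then ionic closure. The chosen plan is the better on stereocontrol at C8/C8′ (two anti additions on a rigid lactone under auxiliary control). The alternative is the better on step count and the equal in protecting-group compatibility.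

Key step: step 7

Remarks on the chemistry (assumptions):
- Compounds 21, 23 and 31 are treated as purchasable.
- The antipode of the chiral diene (step 5) and of the pybox ligand (step 21) is the one that gives the stated configuration; which one does so is to be fixed on a model substrate.
- C2 is S in 10, R in 13 and S in 15 only because the CIP priorities change; the centre is not touched after step 5.
- The ring D silyl ether is kept as triisopropylsilyl, and the key step is run at 365 nm so that the C–Br bond is not excited.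

## Steps

Step 1
Reactants: 1 2′-hydroxy-3′-methoxyacetophenone
Product: 2 5′-bromo-2′-hydroxy-3′-methoxyacetophenone
Conditions: NBS, MeCN, 0 °C to rt
Reagents that add atoms: N-bromosuccinimide, O=C1CCC(=O)N1Br
Why: Electrophilic aromatic bromination; the phenol directs para to itself (C5′), the only open activated position not flanked by two substituents.

Step 2
Reactants: 2 5′-bromo-2′-hydroxy-3′-methoxyacetophenone; 3 N,N-dimethylformamide dimethyl acetal
Product: 5 6-bromo-8-methoxy-4H-chromen-4-one, via enaminone 4 (not isolated)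
Conditions: toluene, 95 °C; then conc. HCl, CH2Cl2, rt
Reagents that add atoms: none
Why: Condensation of the methyl ketone with the amide acetal gives the enaminone; acid then promotes addition of the phenol to the β-carbon and loss of dimethylamine (standard chromone synthesis).

Step 3
Reactants: 6 4-bromo-2-methoxyphenol
Product: 7 (4-bromo-2-methoxyphenoxy)triisopropylsilane
Conditions: TIPSCl, imidazole, DMF, rt
Reagents that add atoms: triisopropylsilyl chloride, CC(C)[Si](Cl)(C(C)C)C(C)C
Why: Phenol silylation; the bulky silyl ether survives n-BuLi, magnesium insertion, aqueous KOH, LiN(SiMe3)2 and hydride reagents used later.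

Step 4
Reactants: 7 (4-bromo-2-methoxyphenoxy)triisopropylsilane
Product: 9 [3-methoxy-4-(triisopropylsilyloxy)phenyl]boronic acid, via aryllithium 8 (not isolated)
Conditions: n-BuLi, THF, −78 °C; B(OiPr)3, −78 °C to rt; aq. NH4Cl
Reagents that add atoms: triisopropyl borate, CC(C)OB(OC(C)C)OC(C)C; water, O
Why: Bromine–lithium exchange, borylation and hydrolysis; lithium sits para to the silyloxy group, so no silyl migration can occur.

Step 5
Reactants: 5 6-bromo-8-methoxy-4H-chromen-4-one; 9 [3-methoxy-4-(triisopropylsilyloxy)phenyl]boronic acid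
Product: 10 (2S)-6-bromo-8-methoxy-2-[3-methoxy-4-(triisopropylsilyloxy)phenyl]chroman-4-one
Conditions: [Rh(C2H4)2Cl]2 (2.5 mol %), chiral bicyclo[2.2.2]octa-2,5-diene ligand (5.5 mol %), aq. KOH (0.3 equiv), toluene, 30 °C
Reagents that add atoms: none
Why: Hayashi–Miyaura asymmetric 1,4-addition of the aryl–rhodium species to C2 of the chromone; the chiral diene selects the enantioface and sets C2. The aryl bromide is inert to monovalent rhodium under these conditions, and the mild base and low temperature limit retro-oxa-Michael racemisation.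

Step 6
Reactants: 10 (2S)-flavanone
Product: 13 (2R)-6-bromo-3-diazo-8-methoxy-2-[3-methoxy-4-(triisopropylsilyloxy)phenyl]chroman-4-one, via lithium enolate 11 (not isolated), via trifluoroacetyl diketone 12 (not isolated)
Conditions: LiN(SiMe3)2, THF, −78 °C; CF3CO2CH2CF3, −78 °C; then p-ABSA, Et3N, H2O (1 equiv), MeCN, 0 °C to rt
Reagents that add atoms: 4-acetamidobenzenesulfonyl azide, CC(=O)Nc1ccc(cc1)S(=O)(=O)N=[N+]=[N-]
Why: Deacylative Regitz diazo transfer; C3 is trifluoroacetylated at −78 °C, where E1cB opening of the enolate is slow, and the activated dicarbonyl then takes the diazo group with a mild amine base and loses the trifluoroacetyl group. C2 is not involved.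

Step 7
Reactants: 13 (2R)-3-diazoflavanone
Product: 15 methyl (2S,3R)-5-bromo-7-methoxy-2-[3-methoxy-4-(triisopropylsilyloxy)phenyl]-2,3-dihydro-1-benzofuran-3-carboxylate (2,3-cis), via ketene 14 (not isolated)
Conditions: hν (365 nm LED), MeOH/CH2Cl2 (4:1), 0 °C, Ar
Reagents that add atoms: methanol, CO
Why: Photochemical Wolff rearrangement used as a ring contraction: excitation expels N2 and, because the ring holds C=O and C=N2 s-cis, the C4–C4a bond lies anti-periplanar to the departing nitrogen, so C4a shifts to C3 in step with N2 loss to give ketene 14. The closest known reaction is the photolytic contraction of cyclic 2-diazo-1-ketones such as 2-diazo-1-tetralones to indane-1-carboxylates. The ring O1–C2–C3–C3a–C7a is closed by a 1,2-shift that excises C4 from the pyranone, not by a cyclisation. Methanol adds to the ketene and the ester enol is protonated at C3 from the face opposite the C2 aryl group, which puts the ester cis to that group; C3 is thus set by substrate control from C2, which is untouched. The step needs migration to win over hydride shift from C2 (flavone) and over O–H insertion, which the locked s-cis geometry favours, and kinetic protonation, which neutral medium and low temperature favour. Light at 365 nm excites only the diazo ketone and spares the C–Br bond and the product.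

Step 8
Reactants: 15 cis methyl ester
Product: 16 [(2S,3S)-5-bromo-7-methoxy-2-[3-methoxy-4-(triisopropylsilyloxy)phenyl]-2,3-dihydro-1-benzofuran-3-yl]methanol
Conditions: iBu2AlH (3 equiv), CH2Cl2, −78 to −40 °C; aq. potassium sodium tartrate
Reagents that add atoms: none
Why: Ester reduction through non-basic aluminium alkoxides at low temperature, run on the crude photolysate, so the acidic C3–H is not epimerised to the more stable trans series before the carbonyl is gone.

Step 9
Reactants: 16 cis alcohol
Product: 17 (2S,3S)-5-bromo-3-[(tert-butyldimethylsilyloxy)methyl]-7-methoxy-2-[3-methoxy-4-(triisopropylsilyloxy)phenyl]-2,3-dihydro-1-benzofuran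
Conditions: TBSCl, imidazole, DMF, rt
Reagents that add atoms: tert-butyldimethylsilyl chloride, CC(C)(C)[Si](C)(C)Cl
Why: Standard silylation of the primary alcohol.

Step 10
Reactants: 17 silyl ether bromide
Product: 19 (2S,3S)-3-[(tert-butyldimethylsilyloxy)methyl]-7-methoxy-2-[3-methoxy-4-(triisopropylsilyloxy)phenyl]-2,3-dihydro-1-benzofuran-5-carbaldehyde, via aryllithium 18 (not isolated)
Conditions: n-BuLi, THF, −78 °C; DMF, −78 to 0 °C; aq. NH4Cl
Reagents that add atoms: N,N-dimethylformamide, CN(C)C=O
Why: Bromine–lithium exchange is faster than any deprotonation at −78 °C; formylation with DMF (Bouveault aldehyde synthesis).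

Step 11
Reactants: 19 aldehyde
Product: 20 2-{(2S,3S)-3-[(tert-butyldimethylsilyloxy)methyl]-7-methoxy-2-[3-methoxy-4-(triisopropylsilyloxy)phenyl]-2,3-dihydro-1-benzofuran-5-yl}-1,3-dithiane
Conditions: HS(CH2)3SH, I2 (5 mol %), CH2Cl2, 0 °C to rt
Reagents that add atoms: propane-1,3-dithiol, SCCCS
Why: Thioacetalisation under mild iodine catalysis, avoiding strong Lewis acids that could ionise C2–O1 or strip the silyl ethers.

Step 12
Reactants: 21 4-hydroxy-3-iodo-5-methoxybenzaldehyde
Product: 22 4-formyl-2-iodo-6-methoxyphenyl 2,2-dimethylpropanoate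
Conditions: PivCl, Et3N, DMAP (cat.), CH2Cl2, 0 °C to rt
Reagents that add atoms: pivaloyl chloride, CC(C)(C)C(=O)Cl
Why: Phenol acylation; the pivalate is non-enolisable and hindered, so it survives the enolate in step 13 and is removed by the hydride in step 15.

Step 13
Reactants: 20 dithiane; 23 (5R)-5-{[(1R,2S,5R)-5-methyl-2-(propan-2-yl)cyclohexyl]oxy}furan-2(5H)-one; 22 pivalate aldehyde
Product: 26 (3S,4R,5R)-lactone adduct (carbinol epimers), via lithiated dithiane 24 (not isolated), via lactone enolate 25 (not isolated)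
Conditions: n-BuLi, THF, −78 to −30 °C; 23, −78 °C; 22, −78 °C; aq. NH4Cl
Reagents that add atoms: none
Why: Corey–Seebach umpolung in a tandem conjugate addition–aldol: the 2-aryl dithiane anion adds 1,4 to the γ-alkoxybutenolide anti to the menthyloxy group (sets C8′), and the enolate is trapped by the aldehyde anti to the new substituent (sets C8). The carbinol at C7 forms as a mixture, which step 16 makes irrelevant.

Step 14
Reactants: 26 lactone adduct
Product: 27 (3S,4R,5R)-keto lactone (carbinol epimers)
Conditions: MeI, CaCO3, MeCN/H2O (9:1), 40 °C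
Reagents that add atoms: water, O
Why: S-methylation and hydrolysis unmask the C7′ ketone in a buffered, near-neutral medium that leaves the silyl ethers, pivalate, lactone acetal and C2–O1 untouched.

Step 15
Reactants: 27 keto lactone
Product: 28 (2R,3R)-1-(4-hydroxy-3-iodo-5-methoxyphenyl)-4-(ring C aryl)-2,3-bis(hydroxymethyl)butane-1,4-diol (C1/C4 carbinol epimers)
Conditions: LiBH4, THF, 0 °C to rt; aq. NH4Cl
Reagents that add atoms: none
Why: One hydride reagent reduces the ketone, the lactone carbonyl and the acetal carbon (through its ring-opened aldehyde, releasing menthol) and cleaves the aryl pivalate; the aryl iodide and silyl ethers are inert to LiBH4, and C8/C8′ are not touched.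

Step 16
Reactants: 28 pentaol
Product: 29 4-[(1S,3aR,4S,6aR)-4-(ring C aryl)tetrahydro-1H,3H-furo[3,4-c]furan-1-yl]-2-iodo-6-methoxyphenol
Conditions: CSA (10 mol %), 4 Å molecular sieves, CH2Cl2/THF, 0 °C; Et3N quench
Reagents that add atoms: none
Why: Acid-catalysed dehydrative double cycloetherification: the ring B carbinol ionises through a para-quinone methide and the ring C carbinol through a para-alkoxybenzyl cation, and each is captured 5-exo-trig by the primary hydroxyl four atoms away. C7 and C7′ are set here, the aryl groups taking the exo positions on the convex face dictated by C8/C8′; catalytic acid, low temperature and an early quench keep C2–O1 and the silyl ethers intact.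

Step 17
Reactants: 29 furofuran iodophenol
Product: 30 furofuran aryl iodide with ring B tert-butyldimethylsilyl ether
Conditions: TBSCl, imidazole, DMF, rt
Reagents that add atoms: tert-butyldimethylsilyl chloride, CC(C)(C)[Si](C)(C)Cl
Why: Phenol silylation, needed before the halogen–magnesium exchange.

Step 18
Reactants: 7 (4-bromo-2-methoxyphenoxy)triisopropylsilane; 31 3-(tert-butyldimethylsilyloxy)propanal
Product: 33 rac-3-(tert-butyldimethylsilyloxy)-1-[3-methoxy-4-(triisopropylsilyloxy)phenyl]propan-1-ol, via arylmagnesium bromide 32 (not isolated)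
Conditions: Mg turnings, I2 (cat.), THF, rt to 40 °C; 31, −20 to 0 °C; aq. NH4Cl
Reagents that add atoms: none
Why: Magnesium insertion into the aryl bromide gives the Grignard reagent, which adds to the aldehyde carbonyl (Grignard addition); the magnesium alkoxide does not expel the β-silyloxy group at low temperature, and both silyl ethers are inert to the reagent.

Step 19
Reactants: 33 benzylic alcohol
Product: 34 3-(tert-butyldimethylsilyloxy)-1-[3-methoxy-4-(triisopropylsilyloxy)phenyl]propan-1-one
Conditions: MnO2, CH2Cl2, rt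
Reagents that add atoms: none
Why: Selective oxidation of an electron-rich benzylic alcohol under neutral conditions.

Step 20
Reactants: 34 ketone
Product: 36 rac-2-bromo-3-(tert-butyldimethylsilyloxy)-1-[3-methoxy-4-(triisopropylsilyloxy)phenyl]propan-1-one, via silyl enol ether 35 (not isolated)
Conditions: TMSOTf, Et3N, CH2Cl2, 0 °C; NBS, THF, −78 to 0 °C
Reagents that add atoms: N-bromosuccinimide, O=C1CCC(=O)N1Br
Why: Soft enolisation to the silyl enol ether avoids a metal enolate that could expel the β-silyloxy group; bromination then occurs at the only enol carbon. The racemic bromide is what the next step requires.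

Step 21
Reactants: 30 aryl iodide; 36 racemic α-bromo ketone
Product: 39 pentasilylated target (C8″ S), via arylmagnesium chloride 37 (not isolated), via arylzinc iodide 38 (not isolated)
Conditions: iPrMgCl·LiCl, THF, −20 °C; ZnI2, THF, −20 to 0 °C; then 36, NiCl2·glyme (10 mol %), chiral pybox ligand (13 mol %), glyme/THF, −30 °C
Reagents that add atoms: none
Why: Iodine–magnesium exchange (no migration of the ortho silyl group at magnesium) and transmetalation give the arylzinc; nickel-catalysed stereoconvergent Negishi arylation of the racemic secondary α-bromo ketone then proceeds through a planar α-keto radical, and the chiral pybox–nickel aryl complex sets C8″. The low-temperature, non-basic conditions do not epimerise the product.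

Step 22
Reactants: 39 pentasilylated target
Product: 40 CNP0174045.1
Conditions: TBAF/AcOH (1:1), THF, 0 °C to rt; pH 6 phosphate buffer work-up
Reagents that add atoms: none
Why: Buffered fluoride cleaves the three aryl and two primary silyl ethers near neutrality, which avoids epimerisation at C8″, loss of formaldehyde or water, and acid-induced closure of the ring B phenol onto the ketone.

## Compound list

1 | 2′-hydroxy-3′-methoxyacetophenone | COc1cccc(C(C)=O)c1O | starting material
2 | 5′-bromo-2′-hydroxy-3′-methoxyacetophenone | COc1cc(Br)cc(C(C)=O)c1O | intermediate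
3 | N,N-dimethylformamide dimethyl acetal | COC(OC)N(C)C | starting material
4 | (E)-1-(5-bromo-2-hydroxy-3-methoxyphenyl)-3-(dimethylamino)prop-2-en-1-one | COc1cc(Br)cc(C(=O)/C=C/N(C)C)c1O | intermediate
5 | 6-bromo-8-methoxy-4H-chromen-4-one | COc1cc(Br)cc2c(=O)ccoc12 | intermediate
6 | 4-bromo-2-methoxyphenol | COc1cc(Br)ccc1O | starting material
7 | (4-bromo-2-methoxyphenoxy)triisopropylsilane | COc1cc(Br)ccc1O[Si](C(C)C)(C(C)C)C(C)C | intermediate
8 | [3-methoxy-4-(triisopropylsilyloxy)phenyl]lithium | COc1cc([Li])ccc1O[Si](C(C)C)(C(C)C)C(C)C | intermediate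
9 | [3-methoxy-4-(triisopropylsilyloxy)phenyl]boronic acid | COc1cc(B(O)O)ccc1O[Si](C(C)C)(C(C)C)C(C)C | intermediate
10 | (2S)-6-bromo-8-methoxy-2-[3-methoxy-4-(triisopropylsilyloxy)phenyl]chroman-4-one | Brc1cc(OC)c2c(c1)C(=O)C[C@@H](c1ccc(O[Si](C(C)C)(C(C)C)C(C)C)c(OC)c1)O2 | intermediate
11 | lithium C3–C4 enolate of 10 (C2 unchanged) | Brc1cc(OC)c2c(c1)C(O[Li])=C[C@@H](c1ccc(O[Si](C(C)C)(C(C)C)C(C)C)c(OC)c1)O2 | intermediate
12 | 3-(trifluoroacetyl) derivative of 10 (C3 epimers or enol, C2 unchanged) | Brc1cc(OC)c2c(c1)C(=O)C(C(=O)C(F)(F)F)[C@@H](c1ccc(O[Si](C(C)C)(C(C)C)C(C)C)c(OC)c1)O2 | intermediate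
13 | (2R)-6-bromo-3-diazo-8-methoxy-2-[3-methoxy-4-(triisopropylsilyloxy)phenyl]chroman-4-one | Brc1cc(OC)c2c(c1)C(=O)C(=[N+]=[N-])[C@@H](c1ccc(O[Si](C(C)C)(C(C)C)C(C)C)c(OC)c1)O2 | intermediate
14 | {5-bromo-7-methoxy-2-[3-methoxy-4-(triisopropylsilyloxy)phenyl]-1-benzofuran-3(2H)-ylidene}methanone (ketene, C2 unchanged) | Brc1cc(OC)c2c(c1)C(=C=O)[C@@H](c1ccc(O[Si](C(C)C)(C(C)C)C(C)C)c(OC)c1)O2 | intermediate
15 | methyl (2S,3R)-5-bromo-7-methoxy-2-[3-methoxy-4-(triisopropylsilyloxy)phenyl]-2,3-dihydro-1-benzofuran-3-carboxylate (cis) | Brc1cc(OC)c2c(c1)[C@@H](C(=O)OC)[C@@H](c1ccc(O[Si](C(C)C)(C(C)C)C(C)C)c(OC)c1)O2 | intermediate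
16 | [(2S,3S)-5-bromo-7-methoxy-2-[3-methoxy-4-(triisopropylsilyloxy)phenyl]-2,3-dihydro-1-benzofuran-3-yl]methanol | Brc1cc(OC)c2c(c1)[C@@H](CO)[C@@H](c1ccc(O[Si](C(C)C)(C(C)C)C(C)C)c(OC)c1)O2 | intermediate
17 | (2S,3S)-5-bromo-3-[(tert-butyldimethylsilyloxy)methyl]-7-methoxy-2-[3-methoxy-4-(triisopropylsilyloxy)phenyl]-2,3-dihydro-1-benzofuran | Brc1cc(OC)c2c(c1)[C@@H](CO[Si](C)(C)C(C)(C)C)[C@@H](c1ccc(O[Si](C(C)C)(C(C)C)C(C)C)c(OC)c1)O2 | intermediate
18 | 5-lithio analogue of 17 | [Li]c1cc(OC)c2c(c1)[C@@H](CO[Si](C)(C)C(C)(C)C)[C@@H](c1ccc(O[Si](C(C)C)(C(C)C)C(C)C)c(OC)c1)O2 | intermediate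
19 | (2S,3S)-3-[(tert-butyldimethylsilyloxy)methyl]-7-methoxy-2-[3-methoxy-4-(triisopropylsilyloxy)phenyl]-2,3-dihydro-1-benzofuran-5-carbaldehyde | O=Cc1cc(OC)c2c(c1)[C@@H](CO[Si](C)(C)C(C)(C)C)[C@@H](c1ccc(O[Si](C(C)C)(C(C)C)C(C)C)c(OC)c1)O2 | intermediate
20 | 2-(benzofuran-5-yl)-1,3-dithiane derived from 19 | C1CSC(SC1)c1cc(OC)c2c(c1)[C@@H](CO[Si](C)(C)C(C)(C)C)[C@@H](c1ccc(O[Si](C(C)C)(C(C)C)C(C)C)c(OC)c1)O2 | intermediate
21 | 4-hydroxy-3-iodo-5-methoxybenzaldehyde | COc1cc(C=O)cc(I)c1O | starting material
22 | 4-formyl-2-iodo-6-methoxyphenyl 2,2-dimethylpropanoate | COc1cc(C=O)cc(I)c1OC(=O)C(C)(C)C | intermediate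
23 | (5R)-5-{[(1R,2S,5R)-5-methyl-2-(propan-2-yl)cyclohexyl]oxy}furan-2(5H)-one | O=C1C=C[C@H](O[C@@H]2C[C@H](C)CC[C@H]2C(C)C)O1 | starting material
24 | 2-lithio derivative of dithiane 20 | [Li]C1(SCCCS1)c1cc(OC)c2c(c1)[C@@H](CO[Si](C)(C)C(C)(C)C)[C@@H](c1ccc(O[Si](C(C)C)(C(C)C)C(C)C)c(OC)c1)O2 | intermediate
25 | lithium enolate of the (4R,5R)-4-(2-aryl-1,3-dithian-2-yl)-5-(menthyloxy)lactone | [Li]OC1=C[C@@H](C2(SCCCS2)c2cc(OC)c3c(c2)[C@@H](CO[Si](C)(C)C(C)(C)C)[C@@H](c2ccc(O[Si](C(C)C)(C(C)C)C(C)C)c(OC)c2)O3)[C@H](O[C@@H]2C[C@H](C)CC[C@H]2C(C)C)O1 | intermediate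
26 | (3S,4R,5R)-3-[hydroxy(3-iodo-5-methoxy-4-pivaloyloxyphenyl)methyl]-4-[2-(ring C aryl)-1,3-dithian-2-yl]-5-(menthyloxy)dihydrofuran-2(3H)-one (carbinol epimers) | O=C1[C@H](C(O)c2cc(OC)c(OC(=O)C(C)(C)C)c(I)c2)[C@@H](C2(SCCCS2)c2cc(OC)c3c(c2)[C@@H](CO[Si](C)(C)C(C)(C)C)[C@@H](c2ccc(O[Si](C(C)C)(C(C)C)C(C)C)c(OC)c2)O3)[C@H](O[C@@H]2C[C@H](C)CC[C@H]2C(C)C)O1 | intermediate
27 | (3S,4R,5R)-4-(ring C aroyl)-3-[hydroxy(3-iodo-5-methoxy-4-pivaloyloxyphenyl)methyl]-5-(menthyloxy)dihydrofuran-2(3H)-one (carbinol epimers) | O=C1[C@H](C(O)c2cc(OC)c(OC(=O)C(C)(C)C)c(I)c2)[C@@H](C(=O)c2cc(OC)c3c(c2)[C@@H](CO[Si](C)(C)C(C)(C)C)[C@@H](c2ccc(O[Si](C(C)C)(C(C)C)C(C)C)c(OC)c2)O3)[C@H](O[C@@H]2C[C@H](C)CC[C@H]2C(C)C)O1 | intermediate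
28 | (2R,3R)-1-(4-hydroxy-3-iodo-5-methoxyphenyl)-4-(ring C aryl)-2,3-bis(hydroxymethyl)butane-1,4-diol (C1/C4 epimers) | OC(c1cc(OC)c(O)c(I)c1)[C@@H](CO)[C@H](CO)C(O)c1cc(OC)c2c(c1)[C@@H](CO[Si](C)(C)C(C)(C)C)[C@@H](c1ccc(O[Si](C(C)C)(C(C)C)C(C)C)c(OC)c1)O2 | intermediate
29 | 4-[(1S,3aR,4S,6aR)-4-{(2S,3S)-3-[(tert-butyldimethylsilyloxy)methyl]-7-methoxy-2-[3-methoxy-4-(triisopropylsilyloxy)phenyl]-2,3-dihydro-1-benzofuran-5-yl}tetrahydro-1H,3H-furo[3,4-c]furan-1-yl]-2-iodo-6-methoxyphenol | COc1cc(cc(I)c1O)[C@H]1OC[C@H]2[C@@H]1CO[C@@H]2c1cc(OC)c2c(c1)[C@@H](CO[Si](C)(C)C(C)(C)C)[C@@H](c1ccc(O[Si](C(C)C)(C(C)C)C(C)C)c(OC)c1)O2 | intermediate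
30 | tert-butyldimethylsilyl ether of 29 at the ring B phenol | COc1cc(cc(I)c1O[Si](C)(C)C(C)(C)C)[C@H]1OC[C@H]2[C@@H]1CO[C@@H]2c1cc(OC)c2c(c1)[C@@H](CO[Si](C)(C)C(C)(C)C)[C@@H](c1ccc(O[Si](C(C)C)(C(C)C)C(C)C)c(OC)c1)O2 | intermediate
31 | 3-(tert-butyldimethylsilyloxy)propanal | O=CCCO[Si](C)(C)C(C)(C)C | starting material
32 | [3-methoxy-4-(triisopropylsilyloxy)phenyl]magnesium bromide | COc1cc([Mg]Br)ccc1O[Si](C(C)C)(C(C)C)C(C)C | intermediate
33 | rac-3-(tert-butyldimethylsilyloxy)-1-[3-methoxy-4-(triisopropylsilyloxy)phenyl]propan-1-ol | COc1cc(C(O)CCO[Si](C)(C)C(C)(C)C)ccc1O[Si](C(C)C)(C(C)C)C(C)C | intermediate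
34 | 3-(tert-butyldimethylsilyloxy)-1-[3-methoxy-4-(triisopropylsilyloxy)phenyl]propan-1-one | COc1cc(C(=O)CCO[Si](C)(C)C(C)(C)C)ccc1O[Si](C(C)C)(C(C)C)C(C)C | intermediate
35 | (Z)-trimethylsilyl enol ether of 34 | COc1cc(/C(O[Si](C)(C)C)=C/CO[Si](C)(C)C(C)(C)C)ccc1O[Si](C(C)C)(C(C)C)C(C)C | intermediate
36 | rac-2-bromo-3-(tert-butyldimethylsilyloxy)-1-[3-methoxy-4-(triisopropylsilyloxy)phenyl]propan-1-one | COc1cc(C(=O)C(Br)CO[Si](C)(C)C(C)(C)C)ccc1O[Si](C(C)C)(C(C)C)C(C)C | intermediate
37 | arylmagnesium chloride from 30 (MgCl in place of I) | COc1cc(cc([Mg]Cl)c1O[Si](C)(C)C(C)(C)C)[C@H]1OC[C@H]2[C@@H]1CO[C@@H]2c1cc(OC)c2c(c1)[C@@H](CO[Si](C)(C)C(C)(C)C)[C@@H](c1ccc(O[Si](C(C)C)(C(C)C)C(C)C)c(OC)c1)O2 | intermediate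
38 | arylzinc iodide from 37 (ZnI in place of MgCl) | COc1cc(cc([Zn]I)c1O[Si](C)(C)C(C)(C)C)[C@H]1OC[C@H]2[C@@H]1CO[C@@H]2c1cc(OC)c2c(c1)[C@@H](CO[Si](C)(C)C(C)(C)C)[C@@H](c1ccc(O[Si](C(C)C)(C(C)C)C(C)C)c(OC)c1)O2 | intermediate
39 | pentasilyl ether of the target: (2S)-3-(tert-butyldimethylsilyloxy)-1-[3-methoxy-4-(triisopropylsilyloxy)phenyl]-2-(ring B aryl)propan-1-one carrying the furofuran and cis-dihydrobenzofuran of 30 | COc1cc(C(=O)[C@H](CO[Si](C)(C)C(C)(C)C)c2cc([C@H]3OC[C@H]4[C@@H]3CO[C@@H]4c3cc(OC)c4c(c3)[C@@H](CO[Si](C)(C)C(C)(C)C)[C@@H](c3ccc(O[Si](C(C)C)(C(C)C)C(C)C)c(OC)c3)O4)cc(OC)c2O[Si](C)(C)C(C)(C)C)ccc1O[Si](C(C)C)(C(C)C)C(C)C | intermediate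
40 | CNP0174045.1 | COc1cc(C(=O)[C@H](CO)c2cc([C@H]3OC[C@H]4[C@@H]3CO[C@@H]4c3cc(OC)c4c(c3)[C@@H](CO)[C@@H](c3ccc(O)c(OC)c3)O4)cc(OC)c2O)ccc1O | target

## Step count and least certain steps

Total: 22 steps. Longest linear sequence: 16 steps (1, 2, 5–11, 13–17, 21, 22).

Step 7 (key step). The most likely failure is loss of chemoselectivity once N2 leaves: any part of the excited diazo ketone that loses nitrogen before C4a begins to move gives a free carbene next to a migratable benzylic hydrogen. That opens hydride shift from C2 (aromatisation to the flavone) and O–H insertion of methanol. A second risk is drift of the kinetic cis arrangement to trans by enolisation of the ester in methanol. Fallback, setting out from 2 and returning at 15: the C3–C2 bond is made by carbenoid C–H insertion instead of ring contraction. Mitsunobu etherification of 2 with [3-methoxy-4-(triisopropylsilyloxy)phenyl]methanol (PPh3, DIAD) would give the aryl benzyl ether F1. Hypervalent-iodine oxidative 1,2-aryl shift of the methyl ketone (PhI(OAc)2, HC(OMe)3, cat. H2SO4, MeOH) would give the methyl arylacetate F2. Diazo transfer (p-ABSA, DBU) would give the aryl diazoacetate F3. Intramolecular insertion into the benzylic ether C–H bond with Rh2(R-PTTL)4 or its antipode (toluene, −60 °C) is known to give cis-2-aryl-2,3-dihydrobenzofuran-3-carboxylates with catalyst control, and would lead to 15.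

Step 6. The most likely failure is partial racemisation at C2 through reversible E1cB opening of the flavanone enolate, or of the trifluoroacetylated dicarbonyl anion, to the 2′-hydroxychalcone and re-closure; the phenoxide is a good leaving group β to the enolate. Fallback, from 10 to 13, with no metal enolate: condensation of 10 with tert-butoxybis(dimethylamino)methane (toluene, 60 °C) would give the enaminone F4. Diazo transfer to F4 with p-ABSA would give 13 with loss of the sulfonyl formamidine.

Step 16. The most likely failure is incomplete kinetic control: re-ionisation of the new benzylic ethers at C7 or C7′ (endo aryl isomers), ionisation of C2–O1 (cis to trans drift of the dihydrobenzofuran) or loss of the primary silyl ether. All of these are ethers at benzylic carbons of oxygenated arenes and differ from the intended ionisation only in rate. Fallback, from 27 to 29, without cations: Dess–Martin oxidation of the C7 carbinol would give diketone F5. Reagent-controlled reduction of both aryl ketones (Me-CBS oxazaborolidine, whichever enantiomer leads to the S carbinols, with catecholborane; Corey–Bakshi–Shibata reduction) would give the (7S,7′S)-diol F6. LiBH4 would give the single pentaol F7. 2,4,6-Triisopropylbenzenesulfonyl chloride in pyridine would sulfonylate only the two primary hydroxyls, the hindered phenol being expected to stay free, and give the bis(sulfonate) F8. Warming F8 with K2CO3 would close both rings by 5-exo-tet displacement at C9 and C9′, with retention at C7 and C7′, to give 29.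

Step 21. The most likely failure is slow or unselective coupling: the arylzinc carries a bulky silyloxy group ortho to the C–Zn bond, and the nickel-bound α-keto alkyl fragment carries a β-silyloxy group that can be lost by β-elimination. Either would lower conversion or the selectivity at C8″. Fallback, from 30 and 35 to 39: palladium-catalysed α-arylation of the silyl enol ether 35 (made as in step 20 and used without bromination) with iodide 30 (Pd(OAc)2, P(t-Bu)3, Bu3SnF, CsF, toluene, 80 °C) would form the same C8″–aryl bond without stereocontrol. 39 and its C8″ epimer F9 are diastereomers and would be separated by chromatography. F9 would be returned to the mixture by amine-mediated equilibration at the acidic C8″ centre.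

## Further compounds

F1 | step 7 | 1-(5-bromo-3-methoxy-2-{[3-methoxy-4-(triisopropylsilyloxy)phenyl]methoxy}phenyl)ethan-1-one | CC(=O)c1cc(Br)cc(OC)c1OCc1ccc(O[Si](C(C)C)(C(C)C)C(C)C)c(OC)c1
F2 | step 7 | methyl 2-(5-bromo-3-methoxy-2-{[3-methoxy-4-(triisopropylsilyloxy)phenyl]methoxy}phenyl)acetate | COC(=O)Cc1cc(Br)cc(OC)c1OCc1ccc(O[Si](C(C)C)(C(C)C)C(C)C)c(OC)c1
F3 | step 7 | methyl 2-diazo-2-(5-bromo-3-methoxy-2-{[3-methoxy-4-(triisopropylsilyloxy)phenyl]methoxy}phenyl)acetate | COC(=O)C(=[N+]=[N-])c1cc(Br)cc(OC)c1OCc1ccc(O[Si](C(C)C)(C(C)C)C(C)C)c(OC)c1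
F4 | step 6 | 6-bromo-3-[(dimethylamino)methylidene]-8-methoxy-2-[3-methoxy-4-(triisopropylsilyloxy)phenyl]chroman-4-one (C2 as in 10) | Brc1cc(OC)c2c(c1)C(=O)C(=CN(C)C)[C@@H](c1ccc(O[Si](C(C)C)(C(C)C)C(C)C)c(OC)c1)O2
F5 | step 16 | (3S,4R,5R)-4-(ring C aroyl)-3-(3-iodo-5-methoxy-4-pivaloyloxybenzoyl)-5-(menthyloxy)dihydrofuran-2(3H)-one | O=C1[C@H](C(=O)c2cc(OC)c(OC(=O)C(C)(C)C)c(I)c2)[C@@H](C(=O)c2cc(OC)c3c(c2)[C@@H](CO[Si](C)(C)C(C)(C)C)[C@@H](c2ccc(O[Si](C(C)C)(C(C)C)C(C)C)c(OC)c2)O3)[C@H](O[C@@H]2C[C@H](C)CC[C@H]2C(C)C)O1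
F6 | step 16 | lactone diol from F5 with both carbinols S | O=C1[C@H]([C@H](O)c2cc(OC)c(OC(=O)C(C)(C)C)c(I)c2)[C@@H]([C@H](O)c2cc(OC)c3c(c2)[C@@H](CO[Si](C)(C)C(C)(C)C)[C@@H](c2ccc(O[Si](C(C)C)(C(C)C)C(C)C)c(OC)c2)O3)[C@H](O[C@@H]2C[C@H](C)CC[C@H]2C(C)C)O1
F7 | step 16 | (1S,2R,3R,4S) single diastereomer of pentaol 28 | O[C@H](c1cc(OC)c(O)c(I)c1)[C@@H](CO)[C@H](CO)[C@H](O)c1cc(OC)c2c(c1)[C@@H](CO[Si](C)(C)C(C)(C)C)[C@@H](c1ccc(O[Si](C(C)C)(C(C)C)C(C)C)c(OC)c1)O2
F8 | step 16 | bis(2,4,6-triisopropylbenzenesulfonate) of F7 at the two primary hydroxyls | O[C@H](c1cc(OC)c(O)c(I)c1)[C@@H](COS(=O)(=O)c1c(C(C)C)cc(C(C)C)cc1C(C)C)[C@H](COS(=O)(=O)c1c(C(C)C)cc(C(C)C)cc1C(C)C)[C@H](O)c1cc(OC)c2c(c1)[C@@H](CO[Si](C)(C)C(C)(C)C)[C@@H](c1ccc(O[Si](C(C)C)(C(C)C)C(C)C)c(OC)c1)O2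
F9 | step 21 | C8″ epimer (R) of 39 | COc1cc(C(=O)[C@@H](CO[Si](C)(C)C(C)(C)C)c2cc([C@H]3OC[C@H]4[C@@H]3CO[C@@H]4c3cc(OC)c4c(c3)[C@@H](CO[Si](C)(C)C(C)(C)C)[C@@H](c3ccc(O[Si](C(C)C)(C(C)C)C(C)C)c(OC)c3)O4)cc(OC)c2O[Si](C)(C)C(C)(C)C)ccc1O[Si](C(C)C)(C(C)C)C(C)C
A1 | alternative 1 | (2R,3R)-1-(3-bromo-4-hydroxy-5-methoxyphenyl)-4-(pivaloylated ring C aryl)-2,3-bis(hydroxymethyl)butane-1,4-diol (carbinol epimers) | OC(c1cc(OC)c(O)c(Br)c1)[C@@H](CO)[C@H](CO)C(O)c1cc(OC)c2c(c1)[C@@H](COC(=O)C(C)(C)C)[C@@H](c1ccc(OC(=O)C(C)(C)C)c(OC)c1)O2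
A2 | alternative 1 | furofuran with ring B bromophenol and pivaloylated cis-phenylcoumaran | Brc1cc(cc(OC)c1O)[C@H]3OC[C@H]4[C@@H]3CO[C@@H]4c3cc(OC)c4c(c3)[C@@H](COC(=O)C(C)(C)C)[C@@H](c3ccc(OC(=O)C(C)(C)C)c(OC)c3)O4
A3 | alternative 2 | (5S)-5-(pivaloylated ring C aryl)furan-2(5H)-one | O=C1C=C[C@@H](c2cc(OC)c3c(c2)[C@@H](COC(=O)C(C)(C)C)[C@@H](c2ccc(OC(=O)C(C)(C)C)c(OC)c2)O3)O1
A4 | alternative 2 | rac-{[chloro(3-bromo-5-methoxy-4-(methoxymethoxy)phenyl)methoxy]methyl}trimethylsilane | COCOc1c(Br)cc(cc1OC)C(Cl)OC[Si](C)(C)C
A5 | alternative 2 | 2,6-diaryl-3,7-dioxabicyclo[3.3.0]octan-8-one with ring B methoxymethyl ether and pivaloylated cis-phenylcoumaran | Brc1cc(cc(OC)c1OCOC)[C@H]3OC[C@H]4[C@@H]3C(=O)O[C@@H]4c3cc(OC)c4c(c3)[C@@H](COC(=O)C(C)(C)C)[C@@H](c3ccc(OC(=O)C(C)(C)C)c(OC)c3)O4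
A6 | alternative 3 | (E)-cinnamyl ether of the ring B aryl(oxiranyl)methanol, C7 as in A7, either epoxide epimer | Brc1cc(cc(OC)c1O[Si](C)(C)C(C)(C)C)[C@@H](OC/C=C/c1cc(OC)c2c(c1)[C@@H](CO[Si](C)(C)C(C)(C)C)[C@@H](c1ccc(O[Si](C)(C)C(C)(C)C)c(OC)c1)O2)C1CO1
A7 | alternative 3 | silylated furofuran–phenylcoumaran with ring B bromide | Brc1cc(cc(OC)c1O[Si](C)(C)C(C)(C)C)[C@H]3OC[C@H]4[C@@H]3CO[C@@H]4c3cc(OC)c4c(c3)[C@@H](CO[Si](C)(C)C(C)(C)C)[C@@H](c3ccc(O[Si](C)(C)C(C)(C)C)c(OC)c3)O4
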